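**Retrosynthetic overview**

- Feature: in ring B the C8 ketone and C9 carbinol sit beside ring-fusion C10, and the quaternary C5 is tied to C8 through C6–C7. This C5–C6–C7–C8(O)–C9(O)–C10 array is what a [3,3] shift of a 2-vinyl-3,3-dimethoxybicyclo[2.2.2]oct-5-en-2-ol leaves behind.
- Late disconnections: C3–O ester (acid 34); C12 alcohol from an aldehyde; C7=C11 by aldol condensation at C7; C3–OH and C4–H by hydroboration of C3=C4; C10–H and C9–O by dissolving-metal reduction of the C9=C10 diosphenol ether.
- Key disconnection: C5–C6 by anionic oxy-Cope rearrangement of vinyl carbinol 10, whose vinyl group and ethano bridge come from vinylmagnesium bromide and phenyl vinyl sulfone.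
- Ring order: ring A first (step 3, the cyclohexene ring of the bicyclo[2.2.2]octenone built from four arene carbons and the two dienophile carbons); ring B second (step 7). The cycloadduct is resolved in step 4.

Key step: step 7

Remark (numbering): decalin atoms carry eremophilane numbers (C3 ester oxygen, C4 and C5 methyls, C5/C10 ring fusion, C8 ketone, C9 carbinol, C7=C11 alkylidene, C12 oxygenated carbon); β is the face of the C5 methyl.

Remark (assumption): cycloadduct 6 is taken as the ortho, endo isomer usual for masked o-benzoquinones; an isomer at the sulfone-bearing carbon would converge on 10 in step 6.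

**Route**

Step 1
Reactants: 1 3,4-dimethylphenol
Product: 2 2-bromo-4,5-dimethylphenol
Conditions: Br2 (1.0 equiv), CH2Cl2, 0 °C
Reagents that add atoms: bromine, BrBr
Why: Electrophilic aromatic bromination ortho to the hydroxyl should go to the open C6 position, because the para position is blocked and C2 is flanked by OH and methyl.

Step 2
Reactants: 2 2-bromo-4,5-dimethylphenol
Product: 3 2-methoxy-4,5-dimethylphenol
Conditions: NaOMe, CuBr (10 mol %), MeOH–DMF, 110 °C; then aq. HCl
Reagents that add atoms: sodium methoxide, [Na+].[O-]C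
Why: Copper-catalysed Ullmann-type methoxylation of an o-bromophenolate is the classical entry to guaiacols (as in the bromovanillin to syringaldehyde conversion).

Step 3
Reactants: 3 2-methoxy-4,5-dimethylphenol; 4 phenyl vinyl sulfone
Product: 6 racemic 3,3-dimethoxy-5,6-dimethyl-7-(phenylsulfonyl)bicyclo[2.2.2]oct-5-en-2-one (sulfone syn to the C5=C6 bridge), via masked o-benzoquinone 5 (not isolated)
Conditions: PhI(OAc)2, MeOH, 4 (5 equiv), slow addition of 3, 0 °C → 50 °C
Reagents that add atoms: methanol, CO
Why: Oxidative dearomatisation of the guaiacol in methanol gives the o-quinone monoketal, which the excess vinyl sulfone (an ethylene equivalent) should trap in a Diels–Alder reaction before it dimerises, giving the racemic adduct.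

Step 4
Reactants: 6 racemic cycloadduct
Product: 7 (1R,4S,7S)-3,3-dimethoxy-5,6-dimethyl-7-(phenylsulfonyl)bicyclo[2.2.2]oct-5-en-2-one
Conditions: preparative SFC, amylose tris(3,5-dimethylphenylcarbamate) phase, CO2–MeOH
Reagents that add atoms: none
Why: Resolution by chromatography on a chiral stationary phase (no bond change) of a UV-active ketone supplies the enantiomer whose C4 bridgehead becomes C10 and dictates C5 in step 7.

Step 5
Reactants: 7 (1R,4S,7S)-cycloadduct; 8 vinylmagnesium bromide
Product: 9 (1R,2R,4S,7S)-3,3-dimethoxy-5,6-dimethyl-7-(phenylsulfonyl)-2-vinylbicyclo[2.2.2]oct-5-en-2-ol (vinyl syn to the C5=C6 bridge)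
Conditions: THF, −40 °C → 0 °C; aq. NH4Cl
Reagents that add atoms: none
Why: Grignard 1,2-addition to this non-enolisable ketone should occur from the face toward the alkene bridge, the other face being screened by the inward C–H of the saturated bridge, which sets C2 with the vinyl group syn to the alkene.

Step 6
Reactants: 9 sulfonyl vinyl carbinol
Product: 10 (1R,2R,4S)-3,3-dimethoxy-5,6-dimethyl-2-vinylbicyclo[2.2.2]oct-5-en-2-ol (vinyl syn to the alkene bridge)
Conditions: 6% Na(Hg), Na2HPO4, MeOH–THF, −20 °C → rt
Reagents that add atoms: none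
Why: Reductive desulfonylation by electron transfer from sodium amalgam cleaves the C–S bond and protonates the carbanion without touching the alkene, ketal or tertiary alcohol.

Step 7
Reactants: 10 vinyl carbinol
Product: 13 (4aS,8aS)-1,1-dimethoxy-4a,5-dimethyl-3,4,4a,7,8,8a-hexahydronaphthalen-2(1H)-one (cis-fused 9,9-dimethoxy-4,5-dimethyldecal-3-en-8-one; 5β-methyl and 10β-H), via potassium alkoxide 11 (not isolated), via potassium enolate 12 (not isolated)
Conditions: KH, 18-crown-6, THF, 0 °C → rt; aq. NH4Cl, −78 °C
Reagents that add atoms: none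
Why: KH with 18-crown-6 gives the dissociated alkoxide 11, whose oxyanion weakens the adjacent C3–C8 bond and triggers a concerted [3,3] shift of the 3-oxido-1,5-diene in which the vinyl terminus C6 bonds to C5 and C3–C8 breaks, giving enolate 12 that is protonated at C7 on work-up. This is the anionic oxy-Cope rearrangement, established for 2-vinylbicyclo[2.2.2]oct-5-en-2-ols derived from masked o-benzoquinone adducts. Ring B (six-membered) is closed by this sigmatropic reorganisation through the boat-like transition state that the cage enforces, not by an exo or endo cyclisation, and ring A emerges as the cyclohexene left from the bicycle. The new quaternary centre C5 is controlled by the existing bridgehead (future C10), because the vinyl terminus can only reach the alkene face turned toward the oxygenated bridge, so a cis fusion results. The step needs [3,3] selectivity over a [1,3] shift or fragmentation, which the rigid boat geometry, strain release and enolate formation should secure, and it needs the syn vinyl geometry set in step 5.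

Step 8
Reactants: 13 cis-fused keto ketal
Product: 14 9-hydroxy-4,5-dimethyldecala-3,9(10)-dien-8-one (diosphenol; 5β-methyl)
Conditions: 3 M aq. HCl, THF, 45 °C
Reagents that add atoms: water, O
Why: Acid hydrolysis of the α-keto ketal unmasks the 8,9-dione, which should tautomerise to the more substituted conjugated enol at C9=C10 (as 3-substituted cyclohexane-1,2-diones and steroidal 3,4-diones do), erasing the cis C10 centre so it can be reset.

Step 9
Reactants: 14 diosphenol
Product: 15 9-(methoxymethoxy)-4,5-dimethyldecala-3,9(10)-dien-8-one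
Conditions: MOMCl, i-Pr2NEt, CH2Cl2, 0 °C → rt
Reagents that add atoms: chloromethyl methyl ether, COCCl
Why: O-Alkylation of the acidic enol hydroxyl gives an enol ether that survives dissolving metal and cannot migrate between the two oxygens.

Step 10
Reactants: 15 MOM enol ether
Product: 17 trans-fused 9α-(methoxymethoxy)-4,5-dimethyldecal-3-en-8-one (5β-methyl and 10α-H), via lithium enolate 16 (not isolated)
Conditions: Li, liq. NH3, THF, t-BuOH (1 equiv), −78 °C; isoprene; NH4Cl; then NaOMe (cat.), MeOH, rt
Reagents that add atoms: none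
Why: Dissolving-metal conjugate reduction should protonate the β-carbon C10 axially, anti to the angular methyl, giving the trans fusion as in octalone reductions, while enolate 16 shields the α-alkoxy ketone until quench; methoxide then equilibrates C9 to the equatorial α-ether, the β-epimer being 1,3-diaxial to the C5 methyl.

Step 11
Reactants: 17 trans-fused ketone
Product: 18 8,8-ethylenedioxy-9α-(methoxymethoxy)-4,5-dimethyl-trans-decal-3-ene
Conditions: HOCH2CH2OH, HC(OEt)3, TsOH·H2O (cat.), CH2Cl2, rt
Reagents that add atoms: ethylene glycol, OCCO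
Why: Acid-catalysed ketalisation with an orthoformate water scavenger at room temperature masks the C8 ketone against borane and should leave the MOM ether intact.

Step 12
Reactants: 18 dioxolane
Product: 20 8,8-ethylenedioxy-9α-(methoxymethoxy)-4β,5β-dimethyl-trans-decalin-3α-ol, via alkylborane 19 (not isolated)
Conditions: BH3·THF, THF, 0 °C → rt; then NaOH, H2O2, 0 °C → rt
Reagents that add atoms: hydrogen peroxide, OO
Why: Hydroboration–oxidation adds H and OH syn and anti-Markovnikov across C3=C4 from the α face, opposite the axial C5 methyl, setting C3 (α-OH) and C4 (β-methyl, cis to the C5 methyl) together.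

Step 13
Reactants: 20 3α-alcohol
Product: 21 8,8-ethylenedioxy-3α-(4-methoxybenzyloxy)-9α-(methoxymethoxy)-4β,5β-dimethyl-trans-decalin
Conditions: NaH, PMBCl, Bu4NI (cat.), DMF, 0 °C → rt
Reagents that add atoms: 4-methoxybenzyl chloride, COc1ccc(CCl)cc1
Why: Williamson etherification gives a PMB ether that withstands the acid and base steps ahead and is later removed oxidatively without touching the MOM ether.

Step 14
Reactants: 21 PMB ether dioxolane
Product: 22 3α-(4-methoxybenzyloxy)-9α-(methoxymethoxy)-4β,5β-dimethyl-trans-decalin-8-one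
Conditions: 1 M aq. HCl, THF, rt
Reagents that add atoms: water, O
Why: Dilute acid should hydrolyse the ketone-derived dioxolane much faster than the formaldehyde-derived MOM acetal or the PMB ether, returning the C8 ketone.

Step 15
Reactants: 22 ketone; 23 1,1-dimethoxypropan-2-one
Product: 25 7-(2-hydroxy-1,1-dimethoxypropan-2-yl) derivative of 22 (aldol adduct; mixture at C7 and C11), via lithium enolate 24 (not isolated)
Conditions: LiN(i-Pr)2, THF, −78 °C; then 23, −78 °C; aq. NH4Cl
Reagents that add atoms: none
Why: Kinetic deprotonation should occur at the open C7 methylene rather than the alkoxy-bearing C9 methine, and the lithium enolate adds in an aldol reaction to the activated α,α-dialkoxy ketone, the two new centres being removed in step 16.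

Step 16
Reactants: 25 aldol adduct
Product: 27 3α-(4-methoxybenzyloxy)-9α-(methoxymethoxy)-12,12-dimethoxy-eremophil-7(11)-en-8-one (mixture of alkene isomers; E drawn), via mesylate 26 (not isolated)
Conditions: MsCl, Et3N, DMAP (cat.), CH2Cl2, 0 °C; then DBU, rt
Reagents that add atoms: none
Why: Mesylation of the tertiary aldol hydroxyl and E1cB elimination through the ketone enolate should give the conjugated tetrasubstituted enone.

Step 17
Reactants: 27 enone acetal
Product: 28 (E)-3α-(4-methoxybenzyloxy)-9α-(methoxymethoxy)-8-oxoeremophil-7(11)-en-12-al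
Conditions: 1 M aq. HCl, THF, rt; then PhSH (10 mol %), Et3N (10 mol %), CH2Cl2, rt
Reagents that add atoms: water, O
Why: Acetal hydrolysis gives a 2-ene-1,4-dicarbonyl in which reversible thiolate conjugate addition should equilibrate the alkene to the E isomer that keeps both carbonyls conjugated and anti (the fumarate-over-maleate preference), placing the formyl carbon cis to C6 and the methyl cis to C8 as in the target.

Step 18
Reactants: 28 PMB ether enal
Product: 29 (E)-3α-hydroxy-9α-(methoxymethoxy)-8-oxoeremophil-7(11)-en-12-al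
Conditions: DDQ, CH2Cl2–pH 7 buffer, 0 °C → rt
Reagents that add atoms: none
Why: Oxidative PMB cleavage (hydride abstraction from the electron-rich benzylic ether, then hydrolysis) frees the C3 alcohol under neutral conditions that spare the MOM ether and the electron-poor ene-dicarbonyl.

Step 19
Reactants: 30 (E)-non-3-en-2-one; 31 triethyl (E)-4-phosphonocrotonate
Product: 33 ethyl (2E,4E,6E)-5-methyldodeca-2,4,6-trienoate, via lithiated phosphonate 32 (not isolated)
Conditions: LiN(SiMe3)2, THF, −78 °C; then 30, −78 °C → rt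
Reagents that add atoms: none
Why: Vinylogous Horner–Wadsworth–Emmons olefination of the methyl ketone extends the enone by four carbons, E at C2=C3 and expected mainly E at the trisubstituted C4=C5 bond, the minor 4Z isomer being removed by chromatography.

Step 20
Reactants: 33 ethyl trienoate
Product: 34 (2E,4E,6E)-5-methyldodeca-2,4,6-trienoic acid
Conditions: LiOH, THF–MeOH–H2O, rt; then aq. HCl
Reagents that add atoms: lithium hydroxide, [Li+].[OH-]
Why: Saponification and acidification give the free acid without disturbing the conjugated triene.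

Step 21
Reactants: 29 C3 alcohol; 34 trienoic acid
Product: 35 (E)-9α-(methoxymethoxy)-12-oxo-8-oxoeremophil-7(11)-en-3α-yl (2E,4E,6E)-5-methyldodeca-2,4,6-trienoate
Conditions: EDC·HCl, DMAP, CH2Cl2, 0 °C → rt
Reagents that add atoms: none
Why: Steglich esterification acylates the only free hydroxyl, the equatorial C3 alcohol, since C12 is present as the aldehyde and O9 as its MOM ether.

Step 22
Reactants: 35 ester enal
Product: 36 (E)-12-hydroxy-9α-(methoxymethoxy)-8-oxoeremophil-7(11)-en-3α-yl (2E,4E,6E)-5-methyldodeca-2,4,6-trienoate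
Conditions: NaBH4, MeOH–CH2Cl2, −78 °C
Reagents that add atoms: none
Why: Borohydride at low temperature should reduce the aldehyde 1,2 far faster than the hindered tetrasubstituted enone ketone or the ester, giving the primary allylic alcohol with the alkene geometry retained.

Step 23
Reactants: 36 MOM ether
Product: 37 CNP0226738.2 (target)
Conditions: Me2BBr, CH2Cl2, −78 °C; then aq. NaHCO3
Reagents that add atoms: none
Why: Dimethylboron bromide cleaves the MOM acetal at low temperature by coordination and bromide transfer, the bromomethyl ether hydrolysing on bicarbonate work-up, which should leave the ester, enone and allylic alcohol intact and release the equatorial 9α-hydroxyl.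

**Compound list**

1 | 3,4-dimethylphenol | Cc1ccc(O)cc1C | starting material
2 | 2-bromo-4,5-dimethylphenol | Cc1cc(O)c(Br)cc1C | intermediate
3 | 2-methoxy-4,5-dimethylphenol | COc1cc(C)c(C)cc1O | intermediate
4 | phenyl vinyl sulfone | C=CS(=O)(=O)c1ccccc1 | starting material
5 | 6,6-dimethoxy-3,4-dimethylcyclohexa-2,4-dien-1-one (masked o-benzoquinone) | O=C1C=C(C)C(C)=CC1(OC)OC | intermediate
6 | racemic (1R*,4S*,7S*)-3,3-dimethoxy-5,6-dimethyl-7-(phenylsulfonyl)bicyclo[2.2.2]oct-5-en-2-one | O=C1C(OC)(OC)[C@H]2C[C@H](S(=O)(=O)c3ccccc3)[C@@H]1C(C)=C2C.O=C1C(OC)(OC)[C@@H]2C[C@@H](S(=O)(=O)c3ccccc3)[C@H]1C(C)=C2C | intermediate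
7 | (1R,4S,7S)-3,3-dimethoxy-5,6-dimethyl-7-(phenylsulfonyl)bicyclo[2.2.2]oct-5-en-2-one | O=C1C(OC)(OC)[C@H]2C[C@H](S(=O)(=O)c3ccccc3)[C@@H]1C(C)=C2C | intermediate
8 | vinylmagnesium bromide | C=C[Mg]Br | starting material
9 | (1R,2R,4S,7S)-3,3-dimethoxy-5,6-dimethyl-7-(phenylsulfonyl)-2-vinylbicyclo[2.2.2]oct-5-en-2-ol | C=C[C@]1(O)C(OC)(OC)[C@H]2C[C@H](S(=O)(=O)c3ccccc3)[C@@H]1C(C)=C2C | intermediate
10 | (1R,2R,4S)-3,3-dimethoxy-5,6-dimethyl-2-vinylbicyclo[2.2.2]oct-5-en-2-ol | C=C[C@]1(O)C(OC)(OC)[C@H]2CC[C@@H]1C(C)=C2C | intermediate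
11 | potassium alkoxide of 10 | C=C[C@]1([O-])C(OC)(OC)[C@H]2CC[C@@H]1C(C)=C2C.[K+] | intermediate
12 | potassium C7=C8 enolate of 13 | C1CC[C@@H]2C(OC)(OC)C([O-])=CC[C@]2(C)C=1C.[K+] | intermediate
13 | (4aS,8aS)-1,1-dimethoxy-4a,5-dimethyl-3,4,4a,7,8,8a-hexahydronaphthalen-2(1H)-one (cis-fused) | C1CC[C@@H]2C(OC)(OC)C(=O)CC[C@]2(C)C=1C | intermediate
14 | 9-hydroxy-4,5-dimethyldecala-3,9(10)-dien-8-one (5β-methyl) | O=C1CC[C@]2(C)C(C)=CCCC2=C1O | intermediate
15 | 9-(methoxymethoxy)-4,5-dimethyldecala-3,9(10)-dien-8-one | O=C1CC[C@]2(C)C(C)=CCCC2=C1OCOC | intermediate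
16 | lithium C8=C9 enolate of 17 (10α-H) | C1CC[C@H]2C(OCOC)=C([O-])CC[C@]2(C)C=1C.[Li+] | intermediate
17 | trans-fused 9α-(methoxymethoxy)-4,5-dimethyldecal-3-en-8-one (5β-methyl, 10α-H) | C1CC[C@H]2[C@H](OCOC)C(=O)CC[C@]2(C)C=1C | intermediate
18 | 8,8-ethylenedioxy-9α-(methoxymethoxy)-4,5-dimethyl-trans-decal-3-ene | C1CC[C@H]2[C@H](OCOC)C3(OCCO3)CC[C@]2(C)C=1C | intermediate
19 | 3α-boryl derivative of 20 (alkylborane) | B[C@@H]1CC[C@H]2[C@H](OCOC)C3(OCCO3)CC[C@]2(C)[C@H]1C | intermediate
20 | 8,8-ethylenedioxy-9α-(methoxymethoxy)-4β,5β-dimethyl-trans-decalin-3α-ol | O[C@@H]1CC[C@H]2[C@H](OCOC)C3(OCCO3)CC[C@]2(C)[C@H]1C | intermediate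
21 | 3α-(4-methoxybenzyl) ether of 20 | COc1ccc(CO[C@@H]2CC[C@H]3[C@H](OCOC)C4(OCCO4)CC[C@]3(C)[C@H]2C)cc1 | intermediate
22 | 3α-(4-methoxybenzyloxy)-9α-(methoxymethoxy)-4β,5β-dimethyl-trans-decalin-8-one | COc1ccc(CO[C@@H]2CC[C@H]3[C@H](OCOC)C(=O)CC[C@]3(C)[C@H]2C)cc1 | intermediate
23 | 1,1-dimethoxypropan-2-one | CC(=O)C(OC)OC | starting material
24 | lithium C7=C8 enolate of 22 | COc1ccc(CO[C@@H]2CC[C@H]3[C@H](OCOC)C([O-])=CC[C@]3(C)[C@H]2C)cc1.[Li+] | intermediate
25 | C7 aldol adduct of 22 with 23 (mixture at C7 and C11) | COc1ccc(CO[C@@H]2CC[C@H]3[C@H](OCOC)C(=O)C(C(C)(O)C(OC)OC)C[C@]3(C)[C@H]2C)cc1 | intermediate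
26 | C11 mesylate of 25 | COc1ccc(CO[C@@H]2CC[C@H]3[C@H](OCOC)C(=O)C(C(C)(OS(C)(=O)=O)C(OC)OC)C[C@]3(C)[C@H]2C)cc1 | intermediate
27 | 7(11)-en-8-one 12,12-dimethyl acetal (alkene isomer mixture, E drawn) | COc1ccc(CO[C@@H]2CC[C@H]3[C@H](OCOC)C(=O)/C(=C(\C)C(OC)OC)C[C@]3(C)[C@H]2C)cc1 | intermediate
28 | (E)-3α-(4-methoxybenzyloxy)-9α-(methoxymethoxy)-8-oxoeremophil-7(11)-en-12-al | COc1ccc(CO[C@@H]2CC[C@H]3[C@H](OCOC)C(=O)/C(=C(\C)C=O)C[C@]3(C)[C@H]2C)cc1 | intermediate
29 | (E)-3α-hydroxy-9α-(methoxymethoxy)-8-oxoeremophil-7(11)-en-12-al | O[C@@H]1CC[C@H]2[C@H](OCOC)C(=O)/C(=C(\C)C=O)C[C@]2(C)[C@H]1C | intermediate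
30 | (E)-non-3-en-2-one | CCCCC/C=C/C(C)=O | starting material
31 | triethyl (E)-4-phosphonocrotonate | CCOC(=O)/C=C/CP(=O)(OCC)OCC | starting material
32 | lithium salt of 31 (γ-carbanion) | CCOC(=O)/C=C/[CH-]P(=O)(OCC)OCC.[Li+] | intermediate
33 | ethyl (2E,4E,6E)-5-methyldodeca-2,4,6-trienoate | CCCCC/C=C/C(C)=C/C=C/C(=O)OCC | intermediate
34 | (2E,4E,6E)-5-methyldodeca-2,4,6-trienoic acid | CCCCC/C=C/C(C)=C/C=C/C(=O)O | intermediate
35 | 3α-trienoate of 29 (C12 aldehyde, 9α-OMOM) | CCCCC/C=C/C(C)=C/C=C/C(=O)O[C@@H]1CC[C@H]2[C@H](OCOC)C(=O)/C(=C(\C)C=O)C[C@]2(C)[C@H]1C | intermediate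
36 | 9-O-methoxymethyl ether of the target | CCCCC/C=C/C(C)=C/C=C/C(=O)O[C@@H]1CC[C@H]2[C@H](OCOC)C(=O)/C(=C(\C)CO)C[C@]2(C)[C@H]1C | intermediate
37 | CNP0226738.2: (1R,2R,4aR,5S,8aR)-5-hydroxy-7-[(E)-1-hydroxypropan-2-ylidene]-1,8a-dimethyl-6-oxodecahydronaphthalen-2-yl (2E,4E,6E)-5-methyldodeca-2,4,6-trienoate | CCCCC/C=C/C(C)=C/C=C/C(=O)O[C@@H]1CC[C@H]2[C@H](O)C(=O)/C(=C(\C)CO)C[C@]2(C)[C@H]1C | target

**Step count**

Total steps: 23 (21 in the main line, 2 for acid 34).
Longest linear sequence: 21 steps (steps 1–18 and 21–23).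

**Steps most likely to fail**

Step 10. The C9–O bond may be cleaved reductively if the α-alkoxy ketone is released while metal is still present, or the protonation at C10 may not be fully face-selective. The fallback sets out from 15 and replaces electron transfer by hydrogen-atom transfer: Mn(dpm)3 (catalytic; dpm = dipivaloylmethanate), PhSiH3 and i-PrOH at room temperature under nitrogen. This should reduce the enone chemoselectively by delivering hydrogen to C10 anti to the angular methyl, leaving the isolated C3=C4 alkene and the ether untouched. Brief NaOMe/MeOH equilibration of C9 then returns the route to 17. This fallback passes through no new compound (F0).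

Step 17. The thiol-mediated equilibration may stall at an isomer mixture, or the double bond may drift out of conjugation into ring B through the dienol. The fallback sets out from 22 and avoids the geometric question until the oxygen is introduced. Enolate 24 is added to acetone to give the tertiary aldol F2, which is converted into its mesylate F3 and eliminated with DBU to the isopropylidene enone F4, which has two identical methyls. SeO2 in dioxane at 80 °C should then oxidise the methyl anti to the carbonyl, as it does in β,β-dimethyl acrylates, giving the (E)-enal and returning the route to 28.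

Step 3. Self-dimerisation of dienone 5 may outrun cycloaddition with the electron-poor sulfone, or isomer mixtures may complicate the resolution. The fallback sets out from 3 and generates 5 in the presence of phenyl vinyl sulfide, an electron-rich dienophile that reacts with the electron-poor dienone in the inverse-demand sense. This gives the racemic 7-(phenylthio) cycloadduct F1, whose sulfur is then oxidised chemoselectively with H2O2 and catalytic (NH4)6Mo7O24 in ethanol, returning the route to 6.

Further compounds
F1 | step 3 | racemic (1R*,4S*,7S*)-3,3-dimethoxy-5,6-dimethyl-7-(phenylthio)bicyclo[2.2.2]oct-5-en-2-one | O=C1C(OC)(OC)[C@H]2C[C@H](Sc3ccccc3)[C@@H]1C(C)=C2C.O=C1C(OC)(OC)[C@@H]2C[C@@H](Sc3ccccc3)[C@H]1C(C)=C2C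
F0 | step 10 | none | none
F2 | step 17 | 7-(2-hydroxypropan-2-yl) derivative of 22 (acetone aldol, mixture at C7) | COc1ccc(CO[C@@H]2CC[C@H]3[C@H](OCOC)C(=O)C(C(C)(C)O)C[C@]3(C)[C@H]2C)cc1
F3 | step 17 | mesylate of F2 | COc1ccc(CO[C@@H]2CC[C@H]3[C@H](OCOC)C(=O)C(C(C)(C)OS(C)(=O)=O)C[C@]3(C)[C@H]2C)cc1
F4 | step 17 | 3α-(4-methoxybenzyloxy)-9α-(methoxymethoxy)eremophil-7(11)-en-8-one (isopropylidene enone) | COc1ccc(CO[C@@H]2CC[C@H]3[C@H](OCOC)C(=O)C(=C(C)C)C[C@]3(C)[C@H]2C)cc1
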